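The earlier runs and the new flask were computed for substances that don't exist, and the scatter is random.

If a quick number is what you want, your hunch that reagent costs target will carry one, and a single ratio does the work.

| flask | substrate | reagent | remark | time |
|---|---|---|---|---|
| gamma | 0.0020 M | 0.76 equiv | run made earlier |  |
| zeta | 0.0020 M | 6.7 equiv | run made earlier |  |
| elm | 0.0020 M | 0.600 equiv |  | 3.0 min |
| oak | 0.0020 M | 2.00 equiv |  | 3.0 min |
| alder | 0.0020 M | 5.00 equiv |  | 3.0 min |

| run | time / min | target / % |
|---|---|---|
| gamma | 0.833 | 79.9 |
| gamma | 1.50 | 87.9 |
| gamma | 2.50 | 91.2 |
| gamma | 3.00 | 92.7 |
| zeta | 0.417 | 40.2 |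
| zeta | 1.00 | 54.4 |
| zeta | 2.00 | 55.6 |
| zeta | 3.00 | 56.8 |

(scatter of a reading: 1 percentage point)

- the analysis behind the earlier runs scatters by 1 percentage point, standard deviation
- steps that have been proposed: substrate <-> intermediate A; intermediate A -> target; substrate + reagent -> intermediate B; intermediate B <-> intermediate C
- "hardly changes" means that all values lie within two and a half points (for a concentration: within two and a half percent of the largest)

- amount of target at the end, in percent of the substrate charged for elm, oak, alder, in this order
- the course of these numbers from the first flask to the last (hardly changes / falls, then rises / falls all the way / rises all the way / rises, then falls)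

In the proposed steps, substrate goes to target without reagent and to intermediate B with it. The rate of loss over the rate of target should therefore grow in step with reagent, while the substrate concentration cancels. We replace the falling reagent curve by its mean: each substrate lost takes one reagent, so the mean is the charge less half the loss.

Zeta's last reading, 56.8%, gives 0.117 for what we call the loss per equivalent, a selectivity factor: substrate lost for each unit of target, divided by the mean reagent in equivalents. Gamma reads 0.109, but on a loss of 7.30% with a scatter of 1 percentage point. We lean on zeta, whose loss of 43.2% is larger.

The share of target is then one over one plus the loss per equivalent times the mean reagent. That gives us 93.8% for elm, 81.7% for oak and 63.9% for alder. The check on the mean is cheap: using the plain charge in both zeta and alder moves alder by 0.11 points, so the ratio of charges nearly suffices.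

The forecast says 93.5%, 81.5% and 65%, a course that falls all the way, on the ground “with B/target roughly proportional to reagent equivalents”. Our alder lies 1.1 points below it.

Elm gives 93.4%, oak 81.0% and alder 62.8%, so the row falls all the way.

    substrate ⇌ intermediate A (K = 7.20, k = 0.240 s⁻¹)
    intermediate A → target (k = 0.0490 s⁻¹)
    substrate + reagent → intermediate B (k = 8.80 M⁻¹ s⁻¹)
    intermediate B ⇌ intermediate C (K = 9.60, k = 0.0620 s⁻¹)

At 3.00 min alder still holds 92.6% of its own reagent charge. Read from alder, the loss per equivalent is 0.123. Put into oak's 2.00 equiv, less half the loss, it gives 81.0%, and oak stands at 81.0%.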